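## Retrosynthetic overview

- Last bond: C11–C12, closed by an electroreductive chromium/nickel-catalysed alkenyl iodide–aldehyde (Nozaki–Hiyama–Kishi type) cyclisation that forms the 20-membered ring and the C11 carbinol.
- Before that, the C1–O19 ester joins a West acid (C1–C11, C4 from methyl (S)-3-hydroxy-2-methylpropanoate) to an East alcohol (C12–C24).
- East: statin-type (3R,5S)-diol ester → Fráter–Seebach methylation (C18) → iodoetherification (oxolane, C14) → Z-iodoalkene → alkenylzinc addition at C19 of a lactate-derived C20–C24 alkyne.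
- West: carboalumination, Sonogashira coupling and Z-semi-reduction give the 6E,8Z-diene; Still–Gennari olefination gives the 2Z-enoate; the C5 ketone is unmasked late from a PMB ether.
- Ring order: oxolane (step 4), oxirane (step 25, SN2 inversion at C23), macrolactone ring (step 28).

Assumption: the SMILES is taken as drawn and numbered from the lactone carbonyl (C1) to the oxirane methyl (C24), i.e. 2Z,4S,6E,8Z,11R,12Z,14S,15S,17R,18R,19R,20E,22R,23R.

## Route

Step 1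
Reactants: 1 tert-butyl 2-[(4R,6S)-6-formyl-2,2-dimethyl-1,3-dioxan-4-yl]acetate
Product: 2 tert-butyl 2-[(4R,6S)-6-ethenyl-2,2-dimethyl-1,3-dioxan-4-yl]acetate
Conditions: Ph3PCH3Br, KN(SiMe3)2, THF, 0 °C; then 1, −78 °C → rt
Reagents that add atoms: methyltriphenylphosphonium bromide, C[P+](c1ccccc1)(c1ccccc1)c1ccccc1.[Br-]
Why: Wittig methylenation of the α-alkoxy aldehyde is fast at low temperature, so the bought C15 centre is not epimerised and no new stereocentre arises.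

Step 2
Reactants: 2 tert-butyl 2-[(4R,6S)-6-ethenyl-2,2-dimethyl-1,3-dioxan-4-yl]acetate
Product: 3 tert-butyl (3R,5S)-3,5-dihydroxyhept-6-enoate
Conditions: 1 M HCl (cat.), MeCN/H2O, rt
Reagents that add atoms: none
Why: Acid-catalysed acetonide hydrolysis frees the syn-1,3-diol while the tert-butyl ester resists lactonisation, leaving both bought stereocentres untouched.

Step 3
Reactants: 3 tert-butyl (3R,5S)-3,5-dihydroxyhept-6-enoate
Product: 4 tert-butyl (2R,3R,5S)-3,5-dihydroxy-2-methylhept-6-enoate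
Conditions: LiN(iPr)2 (3.3 equiv), THF, −78 → −20 °C; MeI, DMPU, −78 → −40 °C; aq. NH4Cl
Reagents that add atoms: iodomethane, CI
Why: Fráter–Seebach alkylation: the lithium alkoxide–enolate chelate of the β-hydroxy ester (the third equivalent of base only deprotonates the remote 5-OH) is methylated anti to the C3 oxygen, setting C18 from the bought C17 centre.

Step 4
Reactants: 4 tert-butyl (2R,3R,5S)-3,5-dihydroxy-2-methylhept-6-enoate
Product: 5 tert-butyl (2R)-2-[(2R,4S,5R)-4-hydroxy-5-(iodomethyl)oxolan-2-yl]propanoate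
Conditions: I2, NaHCO3, MeCN, 0 °C, dark
Reagents that add atoms: iodine, [I][I]
Why: Kinetic 5-exo iodoetherification of a 4-pentene-1,3-diol places the allylic hydroxyl in the alkene plane and gives the 2,3-cis oxolane, which with the bought syn-1,3-diol is necessarily the 2,5-trans ring, so C14 is set by C15 and C17.

Step 5
Reactants: 5 tert-butyl (2R)-2-[(2R,4S,5R)-4-hydroxy-5-(iodomethyl)oxolan-2-yl]propanoate
Product: 6 tert-butyl (2R)-2-[(2R,4S,5R)-5-(iodomethyl)-4-methoxyoxolan-2-yl]propanoate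
Conditions: Me3OBF4, 1,8-bis(dimethylamino)naphthalene, CH2Cl2, 0 °C → rt
Reagents that add atoms: trimethyloxonium tetrafluoroborate, C[O+](C)C.F[B-](F)(F)F
Why: O-Methylation with a Meerwein salt and a non-nucleophilic base avoids an alkoxide, so neither oxetane closure onto the cis iodomethyl group nor epimerisation α to the ester can occur.

Step 6
Reactants: 6 tert-butyl (2R)-2-[(2R,4S,5R)-5-(iodomethyl)-4-methoxyoxolan-2-yl]propanoate
Product: 8 tert-butyl (2R)-2-[(2R,4S,5S)-5-(hydroxymethyl)-4-methoxyoxolan-2-yl]propanoate, via formate ester 7 (not isolated)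
Conditions: CsO2CH, DMF, 80 °C; then MeOH, K2CO3 (cat.), 0 °C
Reagents that add atoms: caesium formate, [Cs+].[O-]C=O
Why: SN2 displacement of the primary iodide by formate, then transesterification to methyl formate, gives the primary alcohol without a cationic pathway that could expand the ring; no stereocentre is touched.

Step 7
Reactants: 8 tert-butyl (2R)-2-[(2R,4S,5S)-5-(hydroxymethyl)-4-methoxyoxolan-2-yl]propanoate
Product: 9 tert-butyl (2R)-2-[(2R,4S,5R)-5-formyl-4-methoxyoxolan-2-yl]propanoate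
Conditions: Dess–Martin periodinane, pyridine, CH2Cl2, 0 °C → rt
Reagents that add atoms: none
Why: Buffered Dess–Martin oxidation gives the α-alkoxy aldehyde under near-neutral conditions, so the cis-2,3 relationship is kept; the crude aldehyde is used at once.

Step 8
Reactants: 9 tert-butyl (2R)-2-[(2R,4S,5R)-5-formyl-4-methoxyoxolan-2-yl]propanoate
Product: 10 tert-butyl (2R)-2-{(2R,4S,5S)-5-[(1Z)-2-iodoprop-1-en-1-yl]-4-methoxyoxolan-2-yl}propanoate
Conditions: Ph3PEtI, n-BuLi, THF, rt; I2, −78 °C; NaN(SiMe3)2, −78 → −20 °C; then 9, −78 °C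
Reagents that add atoms: ethyltriphenylphosphonium iodide, CC[P+](c1ccccc1)(c1ccccc1)c1ccccc1.[I-]; iodine, [I][I]
Why: Stork–Zhao-type Wittig olefination with the α-iodoethylidene ylide is kinetically Z-selective (iodine cis to the oxolane carbon), giving the 12Z-iodoalkene needed for the later ring closure.

Step 9
Reactants: 10 tert-butyl (2R)-2-{(2R,4S,5S)-5-[(1Z)-2-iodoprop-1-en-1-yl]-4-methoxyoxolan-2-yl}propanoate
Product: 11 (2R)-2-{(2R,4S,5S)-5-[(1Z)-2-iodoprop-1-en-1-yl]-4-methoxyoxolan-2-yl}propanal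
Conditions: iBu2AlH, CH2Cl2, −78 °C; aq. KNaC4H4O6
Reagents that add atoms: none
Why: Half-reduction with iBu2AlH stops at the stable aluminium hemiacetal of the hindered tert-butyl ester, releasing the aldehyde only on work-up; the alkenyl iodide is inert and C18 is kept by immediate use.

Step 10
Reactants: 12 ethyl (2S)-2-{[(4-methylphenyl)sulfonyl]oxy}propanoate
Product: 13 (2S)-1-oxopropan-2-yl 4-methylbenzenesulfonate
Conditions: iBu2AlH, CH2Cl2, −78 °C; aq. KNaC4H4O6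
Reagents that add atoms: none
Why: Low-temperature iBu2AlH reduction of the lactate ester to the aldehyde leaves the sulfonate and the bought C23 centre untouched.

Step 11
Reactants: 13 (2S)-1-oxopropan-2-yl 4-methylbenzenesulfonate
Product: 14 (2S,3R)-3-hydroxypent-4-yn-2-yl 4-methylbenzenesulfonate
Conditions: HC≡CH, n-BuLi, THF, −78 °C; then 13, −78 °C; aq. NH4Cl at −78 °C
Reagents that add atoms: acetylene, C#C
Why: Acetylide addition under Felkin–Anh (polar, Cornforth) control attacks anti to the sulfonyloxy group and gives the anti (erythro) alcohol (about 5:1 expected), so C22 is set by the bought C23 centre; the cold quench prevents premature oxirane closure.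

Step 12
Reactants: 14 (2S,3R)-3-hydroxypent-4-yn-2-yl 4-methylbenzenesulfonate
Product: 15 (2S,3R)-3-{[tert-butyl(dimethyl)silyl]oxy}pent-4-yn-2-yl 4-methylbenzenesulfonate
Conditions: TBSOTf, 2,6-lutidine, CH2Cl2, −78 → 0 °C
Reagents that add atoms: tert-butyldimethylsilyl trifluoromethanesulfonate, CC(C)(C)[Si](C)(C)OS(=O)(=O)C(F)(F)F
Why: Silyl triflate silylation with a weak hindered base protects the C22 hydroxyl without forming the alkoxide that would displace the neighbouring tosylate.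

Step 13
Reactants: 15 (2S,3R)-3-{[tert-butyl(dimethyl)silyl]oxy}pent-4-yn-2-yl 4-methylbenzenesulfonate; 11 (2R)-2-{(2R,4S,5S)-5-[(1Z)-2-iodoprop-1-en-1-yl]-4-methoxyoxolan-2-yl}propanal
Product: 18 (2S,3R,4E,6R,7S)-3-{[tert-butyl(dimethyl)silyl]oxy}-6-hydroxy-7-{(2R,4S,5S)-5-[(1Z)-2-iodoprop-1-en-1-yl]-4-methoxyoxolan-2-yl}oct-4-en-2-yl 4-methylbenzenesulfonate, via alkenylzirconocene 16 (not isolated), via alkenylzinc 17 (not isolated)
Conditions: Cp2Zr(H)Cl, CH2Cl2, rt; ZnMe2, toluene, −65 °C; then 11, 0 °C; aq. NH4Cl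
Reagents that add atoms: none
Why: Syn hydrozirconation gives the E-alkenyl metal, and after transmetalation the alkenylzinc adds to the α-methyl aldehyde by Felkin–Anh attack reinforced by 1,3-anti induction from the oxolane oxygen, giving the 18,19-syn (19R) alcohol (about 4:1 expected); the alkenyl iodide and tosylate are inert to organozinc.

Step 14
Reactants: 19 methyl (2S)-3-hydroxy-2-methylpropanoate
Product: 20 methyl (2S)-2-methyl-3-[(triethylsilyl)oxy]propanoate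
Conditions: Et3SiCl, imidazole, CH2Cl2, 0 °C
Reagents that add atoms: chlorotriethylsilane, CC[Si](Cl)(CC)CC
Why: Standard silylation of the primary alcohol; the triethylsilyl ether is chosen because it can later be oxidised directly to the aldehyde.

Step 15
Reactants: 20 methyl (2S)-2-methyl-3-[(triethylsilyl)oxy]propanoate
Product: 21 (2S)-2-methyl-3-[(triethylsilyl)oxy]propanal
Conditions: iBu2AlH, CH2Cl2, −78 °C; aq. KNaC4H4O6
Reagents that add atoms: none
Why: Low-temperature iBu2AlH half-reduction of the ester gives the configurationally stable β-silyloxy aldehyde carrying the bought C4 centre.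

Step 16
Reactants: 21 (2S)-2-methyl-3-[(triethylsilyl)oxy]propanal
Product: 22 (3RS,4S)-4-methyl-5-[(triethylsilyl)oxy]pent-1-yn-3-ol
Conditions: HC≡CMgBr, THF, −78 → 0 °C; aq. NH4Cl
Reagents that add atoms: ethynylmagnesium bromide, C#C[Mg]Br
Why: Grignard addition to the aldehyde installs C6–C7; the new carbinol (C5) is carried as both epimers because it becomes the ketone in step 26.

Step 17
Reactants: 22 (3RS,4S)-4-methyl-5-[(triethylsilyl)oxy]pent-1-yn-3-ol
Product: 24 (1E,3RS,4S)-1-iodo-2,4-dimethyl-5-[(triethylsilyl)oxy]pent-1-en-3-ol, via alkenylalane 23 (not isolated)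
Conditions: AlMe3 (3 equiv), Cp2ZrCl2 (0.3 equiv), CH2Cl2, 0 °C → rt; then I2, THF, −30 °C; aq. KNaC4H4O6
Reagents that add atoms: trimethylaluminium, C[Al](C)C; iodine, [I][I]
Why: Negishi zirconium-catalysed carboalumination adds methyl and aluminium syn across the terminal alkyne (methyl to the internal carbon) and iodinolysis proceeds with retention, fixing the 6E geometry.

Step 18
Reactants: 24 (1E,3RS,4S)-1-iodo-2,4-dimethyl-5-[(triethylsilyl)oxy]pent-1-en-3-ol
Product: 25 triethyl{[(2S,3RS,4E)-5-iodo-3-[(4-methoxyphenyl)methoxy]-2,4-dimethylpent-4-en-1-yl]oxy}silane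
Conditions: NaH, 4-MeOC6H4CH2Cl, Bu4NI (cat.), DMF, 0 °C → rt
Reagents that add atoms: 4-methoxybenzyl chloride, COc1ccc(CCl)cc1
Why: Williamson etherification under basic conditions avoids ionising the allylic carbinol and installs a PMB group that can later be removed and oxidised in one operation.

Step 19
Reactants: 25 triethyl{[(2S,3RS,4E)-5-iodo-3-[(4-methoxyphenyl)methoxy]-2,4-dimethylpent-4-en-1-yl]oxy}silane; 26 tert-butyl(but-3-yn-1-yloxy)dimethylsilane
Product: 27 tert-butyl{[(5E,7RS,8S)-7-[(4-methoxyphenyl)methoxy]-6,8-dimethyl-9-[(triethylsilyl)oxy]non-5-en-3-yn-1-yl]oxy}dimethylsilane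
Conditions: Pd(PPh3)2Cl2 (5 mol %), CuI (10 mol %), Et3N, THF, rt
Reagents that add atoms: none
Why: Sonogashira coupling of the alkenyl iodide with the terminal alkyne proceeds with retention of the E geometry and forms the C7–C8 bond.

Step 20
Reactants: 27 tert-butyl{[(5E,7RS,8S)-7-[(4-methoxyphenyl)methoxy]-6,8-dimethyl-9-[(triethylsilyl)oxy]non-5-en-3-yn-1-yl]oxy}dimethylsilane
Product: 28 tert-butyl{[(3Z,5E,7RS,8S)-7-[(4-methoxyphenyl)methoxy]-6,8-dimethyl-9-[(triethylsilyl)oxy]nona-3,5-dien-1-yl]oxy}dimethylsilane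
Conditions: Zn dust (activated with Cu(OAc)2 and AgNO3), MeOH/H2O, 40 °C
Reagents that add atoms: none
Why: Activated-zinc semi-reduction of the conjugated enyne delivers both hydrogens cis on the metal surface and stops at the alkene, giving the 8Z double bond without touching the 6E alkene.

Step 21
Reactants: 28 tert-butyl{[(3Z,5E,7RS,8S)-7-[(4-methoxyphenyl)methoxy]-6,8-dimethyl-9-[(triethylsilyl)oxy]nona-3,5-dien-1-yl]oxy}dimethylsilane
Product: 29 (2R,3RS,4E,6Z)-9-{[tert-butyl(dimethyl)silyl]oxy}-3-[(4-methoxyphenyl)methoxy]-2,4-dimethylnona-4,6-dienal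
Conditions: (COCl)2, DMSO, CH2Cl2, −78 → −40 °C; Et3N, −78 °C → rt
Reagents that add atoms: none
Why: Under Swern conditions a primary triethylsilyl ether is converted directly to the aldehyde while the tert-butyldimethylsilyl and PMB ethers survive, and the low temperature preserves the α-stereocentre (C4).

Step 22
Reactants: 29 (2R,3RS,4E,6Z)-9-{[tert-butyl(dimethyl)silyl]oxy}-3-[(4-methoxyphenyl)methoxy]-2,4-dimethylnona-4,6-dienal
Product: 30 ethyl (2Z,4S,5RS,6E,8Z)-11-{[tert-butyl(dimethyl)silyl]oxy}-5-[(4-methoxyphenyl)methoxy]-2,4,6-trimethylundeca-2,6,8-trienoate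
Conditions: (CF3CH2O)2P(O)CH(CH3)CO2Et, KN(SiMe3)2, 18-crown-6, THF, −78 °C
Reagents that add atoms: ethyl 2-[bis(2,2,2-trifluoroethoxy)phosphoryl]propanoate, CCOC(=O)C(C)P(=O)(OCC(F)(F)F)OCC(F)(F)F
Why: Still–Gennari olefination with the electron-poor phosphonate eliminates fast from the kinetic adduct and gives the 2Z trisubstituted enoate, with C5 still an ether so C4 has no acidic hydrogen.

Step 23
Reactants: 30 ethyl (2Z,4S,5RS,6E,8Z)-11-{[tert-butyl(dimethyl)silyl]oxy}-5-[(4-methoxyphenyl)methoxy]-2,4,6-trimethylundeca-2,6,8-trienoate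
Product: 31 (2Z,4S,5RS,6E,8Z)-11-{[tert-butyl(dimethyl)silyl]oxy}-5-[(4-methoxyphenyl)methoxy]-2,4,6-trimethylundeca-2,6,8-trienoic acid
Conditions: LiOH, THF/MeOH/H2O, 35 °C; then 1 M HCl to pH 4
Reagents that add atoms: lithium hydroxide, [Li+].[OH-]
Why: Saponification of the ethyl ester leaves the silyl and PMB ethers and the Z-alkene intact, since no ketone is yet present to acidify C4.

Step 24
Reactants: 18 (2S,3R,4E,6R,7S)-3-{[tert-butyl(dimethyl)silyl]oxy}-6-hydroxy-7-{(2R,4S,5S)-5-[(1Z)-2-iodoprop-1-en-1-yl]-4-methoxyoxolan-2-yl}oct-4-en-2-yl 4-methylbenzenesulfonate; 31 (2Z,4S,5RS,6E,8Z)-11-{[tert-butyl(dimethyl)silyl]oxy}-5-[(4-methoxyphenyl)methoxy]-2,4,6-trimethylundeca-2,6,8-trienoic acid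
Product: 32 (2S,3R,4E,6R,7R)-3-{[tert-butyl(dimethyl)silyl]oxy}-7-{(2R,4S,5S)-5-[(1Z)-2-iodoprop-1-en-1-yl]-4-methoxyoxolan-2-yl}-2-{[(4-methylphenyl)sulfonyl]oxy}oct-4-en-6-yl (2Z,4S,5RS,6E,8Z)-11-{[tert-butyl(dimethyl)silyl]oxy}-5-[(4-methoxyphenyl)methoxy]-2,4,6-trimethylundeca-2,6,8-trienoate
Conditions: 2-methyl-6-nitrobenzoic anhydride, DMAP, Et3N, CH2Cl2, rt
Reagents that add atoms: none
Why: Shiina mixed-anhydride esterification acylates the hindered secondary C19 alcohol at room temperature, mild enough to keep the Z-enoate from isomerising.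

Step 25
Reactants: 32 (2S,3R,4E,6R,7R)-3-{[tert-butyl(dimethyl)silyl]oxy}-7-{(2R,4S,5S)-5-[(1Z)-2-iodoprop-1-en-1-yl]-4-methoxyoxolan-2-yl}-2-{[(4-methylphenyl)sulfonyl]oxy}oct-4-en-6-yl (2Z,4S,5RS,6E,8Z)-11-{[tert-butyl(dimethyl)silyl]oxy}-5-[(4-methoxyphenyl)methoxy]-2,4,6-trimethylundeca-2,6,8-trienoate
Product: 33 (1E,3R,4R)-4-{(2R,4S,5S)-5-[(1Z)-2-iodoprop-1-en-1-yl]-4-methoxyoxolan-2-yl}-1-[(2R,3R)-3-methyloxiran-2-yl]pent-1-en-3-yl (2Z,4S,5RS,6E,8Z)-11-hydroxy-5-[(4-methoxyphenyl)methoxy]-2,4,6-trimethylundeca-2,6,8-trienoate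
Conditions: Bu4NF, THF, 0 °C → rt; aq. NH4Cl
Reagents that add atoms: none
Why: Fluoride desilylation frees C11–OH and generates the C22 alkoxide, which displaces the neighbouring tosylate by intramolecular SN2 with inversion at C23 to give the trans-(22R,23R) oxirane; no ketone is present yet, so the basic conditions cannot epimerise C4.

Step 26
Reactants: 33 (1E,3R,4R)-4-{(2R,4S,5S)-5-[(1Z)-2-iodoprop-1-en-1-yl]-4-methoxyoxolan-2-yl}-1-[(2R,3R)-3-methyloxiran-2-yl]pent-1-en-3-yl (2Z,4S,5RS,6E,8Z)-11-hydroxy-5-[(4-methoxyphenyl)methoxy]-2,4,6-trimethylundeca-2,6,8-trienoate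
Product: 35 (1E,3R,4R)-4-{(2R,4S,5S)-5-[(1Z)-2-iodoprop-1-en-1-yl]-4-methoxyoxolan-2-yl}-1-[(2R,3R)-3-methyloxiran-2-yl]pent-1-en-3-yl (2Z,4S,6E,8Z)-11-hydroxy-2,4,6-trimethyl-5-oxoundeca-2,6,8-trienoate, via dienyl carbinol 34 (not isolated)
Conditions: DDQ (3 equiv), CH2Cl2/pH 7 buffer, 0 °C → rt
Reagents that add atoms: none
Why: Oxidative PMB cleavage by DDQ is followed in the same flask by DDQ dehydrogenation of the liberated dienylic alcohol to the dienone, so the δ-hydroxy Z-enoate never accumulates to lactonise and the neutral medium spares C4 and the vinyl oxirane.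

Step 27
Reactants: 35 (1E,3R,4R)-4-{(2R,4S,5S)-5-[(1Z)-2-iodoprop-1-en-1-yl]-4-methoxyoxolan-2-yl}-1-[(2R,3R)-3-methyloxiran-2-yl]pent-1-en-3-yl (2Z,4S,6E,8Z)-11-hydroxy-2,4,6-trimethyl-5-oxoundeca-2,6,8-trienoate
Product: 36 (1E,3R,4R)-4-{(2R,4S,5S)-5-[(1Z)-2-iodoprop-1-en-1-yl]-4-methoxyoxolan-2-yl}-1-[(2R,3R)-3-methyloxiran-2-yl]pent-1-en-3-yl (2Z,4S,6E,8Z)-2,4,6-trimethyl-5,11-dioxoundeca-2,6,8-trienoate
Conditions: Dess–Martin periodinane, pyridine, CH2Cl2, 0 °C
Reagents that add atoms: none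
Why: Buffered Dess–Martin oxidation turns the primary C11 alcohol (and any residual C5 carbinol) into the carbonyl without base, so the skipped β,γ-unsaturated aldehyde and C4 survive; the product is used at once.

Step 28
Reactants: 36 (1E,3R,4R)-4-{(2R,4S,5S)-5-[(1Z)-2-iodoprop-1-en-1-yl]-4-methoxyoxolan-2-yl}-1-[(2R,3R)-3-methyloxiran-2-yl]pent-1-en-3-yl (2Z,4S,6E,8Z)-2,4,6-trimethyl-5,11-dioxoundeca-2,6,8-trienoate
Product: 37 CNP0117824.2, (2Z,4S,6E,8Z,11R,12Z,14S,15S,17R,18R,19R)-14,17-epoxy-11-hydroxy-15-methoxy-2,4,6,12,18-pentamethyl-19-{(E)-2-[(2R,3R)-3-methyloxiran-2-yl]ethenyl}-5-oxononadeca-2,6,8,12-tetraen-19-olide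
Conditions: CrCl2 (20 mol %), NiCl2(MeOCH2CH2OMe) (2 mol %), Cp2ZrCl2 (1.2 equiv), LiCl, Bu4NPF6, DMF/THF, Zn anode, Ni-foam cathode, undivided cell, constant current (2.2 F/mol), slow addition of 36 (to 1 mM), rt; aq. work-up
Reagents that add atoms: none
Why: Proposed new method: the cathode keeps the chromium in its divalent state while zerovalent nickel inserts into the C12–I bond and passes the Z-alkenyl group to chromium with retention, the alkenylchromium adds to the C11 aldehyde (far faster than to the C5 ketone) inside the forming 20-membered ring, Cp2ZrCl2 takes the alkoxide from trivalent chromium so that 20 mol % CrCl2 turns over, and syringe-pump feed gives pseudo-high dilution; C11 is set by the macrocycle alone (no chiral ligand), the ring-closing transition state that keeps the C11–C12 bond clear of the oxolane and its cis methoxy group being predicted to give 11R, a selectivity that remains to be measured; the closest known reaction types are the intermolecular electrochemical chromium/nickel-catalysed alkenyl halide–aldehyde coupling and the macrocyclisation with stoichiometric CrCl2, and the electrochemical variant has not been shown for ring closure of such a keto-aldehyde.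

## Compound list

1 | tert-butyl 2-[(4R,6S)-6-formyl-2,2-dimethyl-1,3-dioxan-4-yl]acetate | O=C[C@@H]1C[C@H](CC(=O)OC(C)(C)C)OC(C)(C)O1 | starting material
2 | tert-butyl 2-[(4R,6S)-6-ethenyl-2,2-dimethyl-1,3-dioxan-4-yl]acetate | C=C[C@@H]1C[C@H](CC(=O)OC(C)(C)C)OC(C)(C)O1 | intermediate
3 | tert-butyl (3R,5S)-3,5-dihydroxyhept-6-enoate | C=C[C@@H](O)C[C@@H](O)CC(=O)OC(C)(C)C | intermediate
4 | tert-butyl (2R,3R,5S)-3,5-dihydroxy-2-methylhept-6-enoate | C=C[C@@H](O)C[C@@H](O)[C@@H](C)C(=O)OC(C)(C)C | intermediate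
5 | tert-butyl (2R)-2-[(2R,4S,5R)-4-hydroxy-5-(iodomethyl)oxolan-2-yl]propanoate | O[C@H]1C[C@@H](O[C@H]1CI)[C@@H](C)C(=O)OC(C)(C)C | intermediate
6 | tert-butyl (2R)-2-[(2R,4S,5R)-5-(iodomethyl)-4-methoxyoxolan-2-yl]propanoate | CO[C@H]1C[C@@H](O[C@H]1CI)[C@@H](C)C(=O)OC(C)(C)C | intermediate
7 | formate ester (not isolated): tert-butyl (2R)-2-{(2R,4S,5S)-5-[(formyloxy)methyl]-4-methoxyoxolan-2-yl}propanoate | CO[C@H]1C[C@@H](O[C@H]1COC=O)[C@@H](C)C(=O)OC(C)(C)C | intermediate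
8 | tert-butyl (2R)-2-[(2R,4S,5S)-5-(hydroxymethyl)-4-methoxyoxolan-2-yl]propanoate | CO[C@H]1C[C@@H](O[C@H]1CO)[C@@H](C)C(=O)OC(C)(C)C | intermediate
9 | tert-butyl (2R)-2-[(2R,4S,5R)-5-formyl-4-methoxyoxolan-2-yl]propanoate | CO[C@H]1C[C@@H](O[C@H]1C=O)[C@@H](C)C(=O)OC(C)(C)C | intermediate
10 | tert-butyl (2R)-2-{(2R,4S,5S)-5-[(1Z)-2-iodoprop-1-en-1-yl]-4-methoxyoxolan-2-yl}propanoate | CO[C@H]1C[C@@H](O[C@H]1/C=C(/C)I)[C@@H](C)C(=O)OC(C)(C)C | intermediate
11 | (2R)-2-{(2R,4S,5S)-5-[(1Z)-2-iodoprop-1-en-1-yl]-4-methoxyoxolan-2-yl}propanal | CO[C@H]1C[C@@H](O[C@H]1/C=C(/C)I)[C@@H](C)C=O | intermediate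
12 | ethyl (2S)-2-{[(4-methylphenyl)sulfonyl]oxy}propanoate | CCOC(=O)[C@H](C)OS(=O)(=O)c1ccc(C)cc1 | starting material
13 | (2S)-1-oxopropan-2-yl 4-methylbenzenesulfonate | C[C@H](OS(=O)(=O)c1ccc(C)cc1)C=O | intermediate
14 | (2S,3R)-3-hydroxypent-4-yn-2-yl 4-methylbenzenesulfonate | C[C@H](OS(=O)(=O)c1ccc(C)cc1)[C@H](O)C#C | intermediate
15 | (2S,3R)-3-{[tert-butyl(dimethyl)silyl]oxy}pent-4-yn-2-yl 4-methylbenzenesulfonate | C[C@H](OS(=O)(=O)c1ccc(C)cc1)[C@H](O[Si](C)(C)C(C)(C)C)C#C | intermediate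
16 | alkenylzirconocene (not isolated): chlorido{(1E,3R,4S)-3-{[tert-butyl(dimethyl)silyl]oxy}-4-{[(4-methylphenyl)sulfonyl]oxy}pent-1-en-1-yl}bis(cyclopentadienyl)zirconium | C[C@H](OS(=O)(=O)c1ccc(C)cc1)[C@H](O[Si](C)(C)C(C)(C)C)/C=C/[Zr](Cl)(C1C=CC=C1)C1C=CC=C1 | intermediate
17 | alkenylzinc (not isolated): {(1E,3R,4S)-3-{[tert-butyl(dimethyl)silyl]oxy}-4-{[(4-methylphenyl)sulfonyl]oxy}pent-1-en-1-yl}(methyl)zinc | C[C@H](OS(=O)(=O)c1ccc(C)cc1)[C@H](O[Si](C)(C)C(C)(C)C)/C=C/[Zn]C | intermediate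
18 | (2S,3R,4E,6R,7S)-3-{[tert-butyl(dimethyl)silyl]oxy}-6-hydroxy-7-{(2R,4S,5S)-5-[(1Z)-2-iodoprop-1-en-1-yl]-4-methoxyoxolan-2-yl}oct-4-en-2-yl 4-methylbenzenesulfonate | CO[C@H]1C[C@@H](O[C@H]1/C=C(/C)I)[C@@H](C)[C@H](O)/C=C/[C@@H](O[Si](C)(C)C(C)(C)C)[C@H](C)OS(=O)(=O)c1ccc(C)cc1 | intermediate
19 | methyl (2S)-3-hydroxy-2-methylpropanoate | COC(=O)[C@@H](C)CO | starting material
20 | methyl (2S)-2-methyl-3-[(triethylsilyl)oxy]propanoate | COC(=O)[C@@H](C)CO[Si](CC)(CC)CC | intermediate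
21 | (2S)-2-methyl-3-[(triethylsilyl)oxy]propanal | O=C[C@@H](C)CO[Si](CC)(CC)CC | intermediate
22 | (3RS,4S)-4-methyl-5-[(triethylsilyl)oxy]pent-1-yn-3-ol | C#CC(O)[C@@H](C)CO[Si](CC)(CC)CC | intermediate
23 | alkenylalane (not isolated): dimethyl{(1E,3RS,4S)-3-[(dimethylalumanyl)oxy]-2,4-dimethyl-5-[(triethylsilyl)oxy]pent-1-en-1-yl}alumane | C[Al](C)/C=C(\C)C(O[Al](C)C)[C@@H](C)CO[Si](CC)(CC)CC | intermediate
24 | (1E,3RS,4S)-1-iodo-2,4-dimethyl-5-[(triethylsilyl)oxy]pent-1-en-3-ol | I/C=C(\C)C(O)[C@@H](C)CO[Si](CC)(CC)CC | intermediate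
25 | triethyl{[(2S,3RS,4E)-5-iodo-3-[(4-methoxyphenyl)methoxy]-2,4-dimethylpent-4-en-1-yl]oxy}silane | I/C=C(\C)C(OCc1ccc(OC)cc1)[C@@H](C)CO[Si](CC)(CC)CC | intermediate
26 | tert-butyl(but-3-yn-1-yloxy)dimethylsilane | C#CCCO[Si](C)(C)C(C)(C)C | starting material
27 | tert-butyl{[(5E,7RS,8S)-7-[(4-methoxyphenyl)methoxy]-6,8-dimethyl-9-[(triethylsilyl)oxy]non-5-en-3-yn-1-yl]oxy}dimethylsilane | CC(C)(C)[Si](C)(C)OCCC#C/C=C(\C)C(OCc1ccc(OC)cc1)[C@@H](C)CO[Si](CC)(CC)CC | intermediate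
28 | tert-butyl{[(3Z,5E,7RS,8S)-7-[(4-methoxyphenyl)methoxy]-6,8-dimethyl-9-[(triethylsilyl)oxy]nona-3,5-dien-1-yl]oxy}dimethylsilane | CC(C)(C)[Si](C)(C)OCC/C=C\C=C(/C)C(OCc1ccc(OC)cc1)[C@@H](C)CO[Si](CC)(CC)CC | intermediate
29 | (2R,3RS,4E,6Z)-9-{[tert-butyl(dimethyl)silyl]oxy}-3-[(4-methoxyphenyl)methoxy]-2,4-dimethylnona-4,6-dienal | CC(C)(C)[Si](C)(C)OCC/C=C\C=C(/C)C(OCc1ccc(OC)cc1)[C@@H](C)C=O | intermediate
30 | ethyl (2Z,4S,5RS,6E,8Z)-11-{[tert-butyl(dimethyl)silyl]oxy}-5-[(4-methoxyphenyl)methoxy]-2,4,6-trimethylundeca-2,6,8-trienoate | CC(C)(C)[Si](C)(C)OCC/C=C\C=C(/C)C(OCc1ccc(OC)cc1)[C@@H](C)/C=C(/C)C(=O)OCC | intermediate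
31 | (2Z,4S,5RS,6E,8Z)-11-{[tert-butyl(dimethyl)silyl]oxy}-5-[(4-methoxyphenyl)methoxy]-2,4,6-trimethylundeca-2,6,8-trienoic acid | CC(C)(C)[Si](C)(C)OCC/C=C\C=C(/C)C(OCc1ccc(OC)cc1)[C@@H](C)/C=C(/C)C(=O)O | intermediate
32 | (2S,3R,4E,6R,7R)-3-{[tert-butyl(dimethyl)silyl]oxy}-7-{(2R,4S,5S)-5-[(1Z)-2-iodoprop-1-en-1-yl]-4-methoxyoxolan-2-yl}-2-{[(4-methylphenyl)sulfonyl]oxy}oct-4-en-6-yl (2Z,4S,5RS,6E,8Z)-11-{[tert-butyl(dimethyl)silyl]oxy}-5-[(4-methoxyphenyl)methoxy]-2,4,6-trimethylundeca-2,6,8-trienoate | CO[C@H]1C[C@@H](O[C@H]1/C=C(/C)I)[C@@H](C)[C@H](OC(=O)/C(C)=C\[C@H](C)C(OCc2ccc(OC)cc2)/C(C)=C/C=C\CCO[Si](C)(C)C(C)(C)C)/C=C/[C@@H](O[Si](C)(C)C(C)(C)C)[C@H](C)OS(=O)(=O)c3ccc(C)cc3 | intermediate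
33 | (1E,3R,4R)-4-{(2R,4S,5S)-5-[(1Z)-2-iodoprop-1-en-1-yl]-4-methoxyoxolan-2-yl}-1-[(2R,3R)-3-methyloxiran-2-yl]pent-1-en-3-yl (2Z,4S,5RS,6E,8Z)-11-hydroxy-5-[(4-methoxyphenyl)methoxy]-2,4,6-trimethylundeca-2,6,8-trienoate | CO[C@H]1C[C@@H](O[C@H]1/C=C(/C)I)[C@@H](C)[C@H](OC(=O)/C(C)=C\[C@H](C)C(OCc2ccc(OC)cc2)/C(C)=C/C=C\CCO)/C=C/[C@H]3O[C@@H]3C | intermediate
34 | dienyl carbinol (not isolated): (1E,3R,4R)-4-{(2R,4S,5S)-5-[(1Z)-2-iodoprop-1-en-1-yl]-4-methoxyoxolan-2-yl}-1-[(2R,3R)-3-methyloxiran-2-yl]pent-1-en-3-yl (2Z,4S,5RS,6E,8Z)-5,11-dihydroxy-2,4,6-trimethylundeca-2,6,8-trienoate | CO[C@H]1C[C@@H](O[C@H]1/C=C(/C)I)[C@@H](C)[C@H](OC(=O)/C(C)=C\[C@H](C)C(O)/C(C)=C/C=C\CCO)/C=C/[C@H]2O[C@@H]2C | intermediate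
35 | (1E,3R,4R)-4-{(2R,4S,5S)-5-[(1Z)-2-iodoprop-1-en-1-yl]-4-methoxyoxolan-2-yl}-1-[(2R,3R)-3-methyloxiran-2-yl]pent-1-en-3-yl (2Z,4S,6E,8Z)-11-hydroxy-2,4,6-trimethyl-5-oxoundeca-2,6,8-trienoate | CO[C@H]1C[C@@H](O[C@H]1/C=C(/C)I)[C@@H](C)[C@H](OC(=O)/C(C)=C\[C@H](C)C(=O)/C(C)=C/C=C\CCO)/C=C/[C@H]2O[C@@H]2C | intermediate
36 | (1E,3R,4R)-4-{(2R,4S,5S)-5-[(1Z)-2-iodoprop-1-en-1-yl]-4-methoxyoxolan-2-yl}-1-[(2R,3R)-3-methyloxiran-2-yl]pent-1-en-3-yl (2Z,4S,6E,8Z)-2,4,6-trimethyl-5,11-dioxoundeca-2,6,8-trienoate | CO[C@H]1C[C@@H](O[C@H]1/C=C(/C)I)[C@@H](C)[C@H](OC(=O)/C(C)=C\[C@H](C)C(=O)/C(C)=C/C=C\CC=O)/C=C/[C@H]2O[C@@H]2C | intermediate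
37 | CNP0117824.2, (2Z,4S,6E,8Z,11R,12Z,14S,15S,17R,18R,19R)-14,17-epoxy-11-hydroxy-15-methoxy-2,4,6,12,18-pentamethyl-19-{(E)-2-[(2R,3R)-3-methyloxiran-2-yl]ethenyl}-5-oxononadeca-2,6,8,12-tetraen-19-olide | CO[C@H]1C[C@H]2O[C@H]1/C=C(/C)[C@H](O)C/C=C\C=C(/C)C(=O)[C@@H](C)/C=C(/C)C(=O)O[C@H](/C=C/[C@H]1O[C@@H]1C)[C@@H]2C | target

## Step count and risks

Total step count: 28. Longest linear sequence: 15 steps (1 → 11 by steps 1–9, then steps 13 and 24–28; the chain from 19 through steps 14–23 and 24–28 is equally long).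

The three steps most likely to fail:

Step 28 (the new electrochemical ring closure). It may stall, the vinyl oxirane may be opened by zerovalent nickel or by the chromium salts, or the C11 epimers may form without useful preference. The fallback gives up electrolysis and catalytic chromium altogether and closes the ring with the established reagent-based coupling. It sets out from keto-aldehyde 36, which is added by syringe pump to excess CrCl2 with 1 mol % NiCl2 in degassed DMSO/THF at 2 mM and room temperature, and it comes back to the route at 37. The C11 epimers are separated by chromatography. This fallback makes no compound outside the list, so its entry is none F0.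

Step 13 (facial selectivity at C19). Chelation of zinc by the oxolane oxygen could erode or reverse the Felkin preference. The fallback sets the C19 configuration by substitution instead of by facial selectivity. It sets out from aldehyde 11 and alkyne 15. The same addition is run, and the C19 epimer (2S,3R,4E,6S,7S)-3-{[tert-butyl(dimethyl)silyl]oxy}-6-hydroxy-7-{(2R,4S,5S)-5-[(1Z)-2-iodoprop-1-en-1-yl]-4-methoxyoxolan-2-yl}oct-4-en-2-yl 4-methylbenzenesulfonate F1 is separated from 18. It is then esterified with acid 31 under Mitsunobu conditions (PPh3, diisopropyl azodicarboxylate, toluene, 0 °C). The carboxylate displaces the activated C19 oxygen with inversion, so the fallback comes back to the route at ester 32, where material from both epimers converges.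

Step 24 (esterification of a hindered allylic alcohol with a hindered Z-enoic acid). Acylation may be slow and the activated acid may isomerise to the E-enoate. The fallback builds the Z-alkene after the ester bond instead of before it. It sets out from alcohol 18 and aldehyde 29. Alcohol 18 is acylated with 2-[bis(2,2,2-trifluoroethoxy)phosphoryl]propanoic acid (N,N′-dicyclohexylcarbodiimide, DMAP cat., CH2Cl2) to give (2S,3R,4E,6R,7R)-3-{[tert-butyl(dimethyl)silyl]oxy}-7-{(2R,4S,5S)-5-[(1Z)-2-iodoprop-1-en-1-yl]-4-methoxyoxolan-2-yl}-2-{[(4-methylphenyl)sulfonyl]oxy}oct-4-en-6-yl 2-[bis(2,2,2-trifluoroethoxy)phosphoryl]propanoate F2. Its potassium salt (KN(SiMe3)2, 18-crown-6, THF, −78 °C) undergoes Still–Gennari olefination with aldehyde 29, and the fallback comes back to the route at ester 32.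

Further compounds
F1 | step 13 | (2S,3R,4E,6S,7S)-3-{[tert-butyl(dimethyl)silyl]oxy}-6-hydroxy-7-{(2R,4S,5S)-5-[(1Z)-2-iodoprop-1-en-1-yl]-4-methoxyoxolan-2-yl}oct-4-en-2-yl 4-methylbenzenesulfonate | CO[C@H]1C[C@@H](O[C@H]1/C=C(/C)I)[C@@H](C)[C@@H](O)/C=C/[C@@H](O[Si](C)(C)C(C)(C)C)[C@H](C)OS(=O)(=O)c1ccc(C)cc1
F2 | step 24 | (2S,3R,4E,6R,7R)-3-{[tert-butyl(dimethyl)silyl]oxy}-7-{(2R,4S,5S)-5-[(1Z)-2-iodoprop-1-en-1-yl]-4-methoxyoxolan-2-yl}-2-{[(4-methylphenyl)sulfonyl]oxy}oct-4-en-6-yl 2-[bis(2,2,2-trifluoroethoxy)phosphoryl]propanoate | CO[C@H]1C[C@@H](O[C@H]1/C=C(/C)I)[C@@H](C)[C@H](OC(=O)C(C)P(=O)(OCC(F)(F)F)OCC(F)(F)F)/C=C/[C@@H](O[Si](C)(C)C(C)(C)C)[C@H](C)OS(=O)(=O)c1ccc(C)cc1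
F0 | step 28 | none | none
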